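## Structural features

The target is an isoflavone: a 4-pyranone (ring C) fused to a benzene ring (ring A) through C4a–C8a, with the 3,4-dimethoxyphenyl ring B joined to C3 by one sp2–sp2 bond. Ring A is substituted everywhere except C5: methoxy at C6, a free hydroxyl at C7, a 3-methylbut-2-enyl (prenyl) chain at C8 and the ring oxygen O1 at C8a. There is no stereocentre and no alkene geometry to set; the only stereocentre met on the way is a transient, racemic C3 carbinol that is destroyed again. The fragile element is the C8 prenyl group next to the C7 phenol: acid closes this pair to a 2,2-dimethylchroman, and hydrogenation or electrophilic oxidants attack the trisubstituted alkene. The 4-pyranone also opens with hot hydroxide. The real difficulty is twofold: to place the prenyl chain on C8, between two oxygen-bearing carbons, without ambiguity, and to build ring C with its C3 aryl group without exposing the phenol/prenyl pair to acid. The key step exploits the fact that, once C2=C3 is hydrated, C4 is the formyl carbon of a ring A salicylaldehyde and C3 the carbonyl carbon of a ring B aryl ketone, already tethered through O1–C2, so a polarity-reversed C4 can close the six-membered ring onto C3.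

## Logic of the disconnections

16 ⇒ 15. The bond cut is O7–C of an allyl ether on the C7 oxygen. The phenol is released last because it cyclises onto the C8 chain under acid; a group that leaves under neutral transition-metal catalysis removes that hazard. The skeleton is not simplified, but every earlier step is freed from an acidic, nucleophilic OH. The forward step must ionise the O-allyl unit while the C8 chain, which has no leaving group, stays inert.

15 ⇒ 13. Water is added back across C2=C3, so C3 becomes a tertiary carbinol bearing ring B and C4 stays a ketone. This turns the flat pyranone into an α-hydroxy ketone, the retron of a benzoin reaction. The forward step must remove water without strong acid. It is helped because C2 holds the only β-hydrogens, so only one alkene can form, and the transient C3 stereocentre disappears.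

13 ⇒ 11 (key disconnection). The C3–C4 bond is cut between two carbonyl-level carbons, opening ring C to an aldehyde (C4) and an aryl ketone (C3) still joined through O1–C2. One ring, one C–C bond and the only stereocentre of the route are removed. The forward step needs polarity reversal at C4 and must outrun enolate chemistry of the O1–C2H2–C3(=O) unit.

11 ⇒ 9 + 10. The O1–C2 ether bond is cut; this is the point of convergence, with ring A arriving as 9 and ring B with C2 and C3 as 10. The forward step alkylates a chelated, flanked phenol with a very reactive primary halide. It must be mild enough that the product does not close to a five-membered ring by aldol condensation.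

9 ⇒ 8. The O–allyl bond on the oxygen that becomes O7 is cut. The two hydroxyls of 8 differ: one is chelated to the formyl group, the other is para to it and more acidic. The forward step must etherify only the second, keeping the chelated one for the next ether formation.

8 ⇒ 6. The C8–C1'' bond is cut by a retro-[3,3] shift, which moves the five-carbon unit from carbon to the neighbouring oxygen as a 1,1-dimethylallyl ether. A C–C bond at a crowded ring position is exchanged for a C–O bond at the most reactive hydroxyl. The forward rearrangement has only one open ortho position, since the other carries the methoxy group, but it must be stopped before the product reacts further.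

6 ⇒ 5 ⇒ 3 + 4. The vinyl group is traced to an ethynyl group, and the tertiary C–O bond is then cut to the phenol 3 and the tertiary propargylic chloride 4. The alkyne is what makes a tertiary ether accessible by substitution; the price is a partial hydrogenation that must stop at the alkene.

3 ⇒ 1. The C4–C4a bond (the formyl group) is cut, leaving 1. The forward electrophilic formylation must go to the one ring position that is ortho to one hydroxyl and para to the other.

## Other disconnections considered

Alternative 1: The cut lies in ring A, at O1–C8a and C8–C1'' together, and leads back to 4-methoxy-3-(methoxymethoxy)-2-(trimethylsilyl)phenyl trifluoromethanesulfonate A1 and potassium 2-methylbut-3-en-2-olate A2.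
- Forward step: fluoride would induce 1,2-elimination of A1 across C8–C8a. The oxygen of A2 should add to C8a, the carbon remote from the C7 acetal oxygen. The C8 aryl anion could then take the vinyl terminus through a six-membered array as the O–CMe2 bond breaks, giving 4-methoxy-3-(methoxymethoxy)-2-(3-methylbut-2-enyl)phenol A3.
- In favour: two bonds of the crowded C7–C8–C8a region form in one operation, at ambient temperature, with no hydrogenation and no hot rearrangement. On bond economy of the key step and on mildness of the prenyl installation this alternative is the better plan.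
- Against: A1 needs several steps of its own. Protonation of the C8 anion would compete with allyl transfer. A3 still lacks C4, C3, C2 and ring B, so a formylation at C4a and all of the ring C chemistry would follow. The acetal on O7 would finally have to be removed by acid beside the prenyl chain.
- Comparison: structurally it solves only the ring A substitution, which the chosen plan settles equally well because C6 is blocked (equal on regiocontrol). Mechanistically, an anionic allyl transfer onto a strained triple bond is less secure than an aromatic Claisen rearrangement. In step count it is longer, since it cannot replace the ring closure.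

Alternative 2: The cut is the C4–C4a bond of ring C, leading back to (Z)-3-[4-methoxy-3-(prop-2-enyloxy)phenoxy]-2-(3,4-dimethoxyphenyl)prop-2-enoic acid A4.
- Forward step: activation of A4 as a trifluoroacetyl mixed anhydride would acylate C4a, para to the C7 oxygen, and give 7-allyloxy-3-(3,4-dimethoxyphenyl)-6-methoxychromen-4-one A5. A thermal Claisen shift of the allyl group to C8 (C6 is blocked) and a cross-metathesis exchanging the terminal CH2 for CMe2 would finish the synthesis.
- In favour: ring C forms directly at the chromone oxidation level, so no dehydration is needed (better). The allyl ether is both protecting group and precursor of the prenyl chain, so no protecting group is spent (better). The prenyl alkene is made last and carried through nothing (better). Two steps separate the key product from the target (equal).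
- Against: only the Z acid can cyclise, so the enol ether geometry must be controlled or must equilibrate. The β-aryloxy acrylate is an acid-sensitive enol ether placed in a strongly acidic acylating medium. C8 is a possible, though disfavoured, second acylation site. The Claisen shift on A5 needs about 200 °C. Building A4 takes about as many steps as reaching 11.
- Comparison: mechanistically an electrophilic aromatic substitution against a nucleophilic carbonyl addition. The chosen plan runs near neutrality throughout, which is the safer course for ring closure. Alternative 2 is better on protecting-group economy and about equal in overall step count.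

Alternative 3: The cut goes through ring A itself at C4a–C8a, tracing the benzene ring to (±)-4-{(E)-2-[2-(3,4-dimethoxybenzyl)-1,3-dioxolan-2-yl]ethenyl}-4-methoxy-2-(3-methylbut-2-enyl)-3-(propan-2-yloxy)cyclobut-2-en-1-one A6.
- Forward step: heating should cause a four-electron ring opening with the methoxy group turning outward, then a six-electron closure between the ketene carbon (C8a) and the alkene terminus (C4a). Tautomerisation would give 2-[2-(3,4-dimethoxybenzyl)-1,3-dioxolan-2-yl]-4-methoxy-6-(3-methylbut-2-enyl)-5-(propan-2-yloxy)phenol A7.
- In favour: every ring A substituent is placed by the order in which the four-membered ring is assembled (equal to the chosen plan here, where the blocked C6 position does the same job). The key step needs no reagent and is neutral, which suits the prenyl group (better on mildness of the key step). C4 and the benzylic carbon of ring B arrive already attached.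
- Against: A6 needs a long linear build-up and a separately made functionalised alkenyl metal. After A7, acetal hydrolysis, one-carbon insertion for C2 and cleavage of the isopropyl ether with a boron halide would all be run with a phenol or its ether beside the prenyl chain. That is the acid/prenyl conflict the chosen plan is built to avoid.
- Comparison: a pericyclic benzannulation against a polar organocatalytic ring closure. Constructing the benzene ring is not justified when a correctly oxygenated benzene can be bought. Step economy is clearly worse.

Key step: step 7

Remark: the route keeps the carbon skeletons and the C3–C4 closure of the benzoin precursor 11 and product 13 but carries O7 as an allyl ether instead of an acetal, and separates dehydration (step 8) from deprotection (step 9), so that no acid ever meets the C7 phenol/C8 prenyl pair; re-derivation of the ring A pattern from the target (OMe at C6, O at C7, prenyl at C8) showed no structural error to correct.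

## Route

Step 1
Reactants: 1 4-methoxyresorcinol (4-methoxybenzene-1,3-diol)
Product: 3 2,4-dihydroxy-5-methoxybenzaldehyde, via aryl iminium salt 2 (not isolated)
Conditions: POCl3, DMF, MeCN, −15 °C to rt; then H2O, 50 °C
Reagents that add atoms: N,N-dimethylformamide CN(C)C=O; water O
Why: Vilsmeier–Haack formylation; the chloroiminium electrophile should attack C6 of 1, which is ortho to one hydroxyl, para to the other and unhindered (C2 lies between two hydroxyls, C5 is meta to both), and the iminium salt 2 is hydrolysed to the aldehyde on warming with water.

Step 2
Reactants: 3 2,4-dihydroxy-5-methoxybenzaldehyde; 4 3-chloro-3-methylbut-1-yne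
Product: 5 2-hydroxy-5-methoxy-4-(2-methylbut-3-yn-2-yloxy)benzaldehyde
Conditions: K2CO3, KI (cat.), CuI (cat.), acetone, 56 °C
Reagents that add atoms: none
Why: Copper-assisted O-alkylation of a phenoxide with a tertiary propargylic chloride; the 4-OH, para to the formyl group, is free and the more acidic, while the 2-OH is locked in a hydrogen bond to the aldehyde, so mono-etherification at O4 is expected.

Step 3
Reactants: 5 2-hydroxy-5-methoxy-4-(2-methylbut-3-yn-2-yloxy)benzaldehyde
Product: 6 2-hydroxy-5-methoxy-4-(2-methylbut-3-en-2-yloxy)benzaldehyde
Conditions: H2 (1 atm), Pd/CaCO3 poisoned with Pb(OAc)2, quinoline, EtOAc, rt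
Reagents that add atoms: none
Why: Lindlar semi-hydrogenation; the poisoned catalyst should reduce the terminal alkyne to the vinyl group and stop there, leaving the aldehyde and the tertiary aryl ether untouched.

Step 4
Reactants: 6 2-hydroxy-5-methoxy-4-(2-methylbut-3-en-2-yloxy)benzaldehyde
Product: 8 2,4-dihydroxy-5-methoxy-3-(3-methylbut-2-enyl)benzaldehyde, via cyclohexadienone tautomer 7 (not isolated)
Conditions: PhNEt2, 160 °C, N2
Reagents that add atoms: none
Why: Aromatic Claisen rearrangement; the [3,3] shift with allylic inversion turns the O-bound 1,1-dimethylallyl group into a C-bound 3-methylbut-2-enyl group, and since the other ortho position carries OMe only C3 can accept it, giving dienone 7, which enolises to 8; the basic amine solvent suppresses acid-catalysed cyclisation of the product.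

Step 5
Reactants: 8 2,4-dihydroxy-5-methoxy-3-(3-methylbut-2-enyl)benzaldehyde
Product: 9 2-hydroxy-5-methoxy-3-(3-methylbut-2-enyl)-4-(prop-2-enyloxy)benzaldehyde
Conditions: allyl bromide (1.05 equiv), K2CO3 (1.1 equiv), acetone, rt
Reagents that add atoms: allyl bromide C=CCBr
Why: Williamson etherification; with about one equivalent of base and halide the more acidic, non-chelated 4-OH should react while the 2-OH, hydrogen-bonded to the formyl group, is kept for step 6. The allyl ether is chosen because it can later be removed at neutral pH without touching the prenyl alkene.

Step 6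
Reactants: 9 2-hydroxy-5-methoxy-3-(3-methylbut-2-enyl)-4-(prop-2-enyloxy)benzaldehyde; 10 2-bromo-1-(3,4-dimethoxyphenyl)ethanone
Product: 11 2-[2-(3,4-dimethoxyphenyl)-2-oxoethoxy]-5-methoxy-3-(3-methylbut-2-enyl)-4-(prop-2-enyloxy)benzaldehyde
Conditions: K2CO3, DMF, 0 °C to rt
Reagents that add atoms: none
Why: Williamson etherification (SN2 at the activated α-bromo ketone) of the remaining chelated phenol; a mild carbonate base at or below room temperature is used so that alkylation is complete before the product can enolise and close onto the aldehyde (Rap–Stoermer pathway).

Step 7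
Reactants: 11 2-[2-(3,4-dimethoxyphenyl)-2-oxoethoxy]-5-methoxy-3-(3-methylbut-2-enyl)-4-(prop-2-enyloxy)benzaldehyde
Product: 13 (±)-3-(3,4-dimethoxyphenyl)-3-hydroxy-6-methoxy-8-(3-methylbut-2-enyl)-7-(prop-2-enyloxy)chroman-4-one, via Breslow enaminol 12 (not isolated)
Conditions: 2-mesityl-6,7-dihydro-5H-pyrrolo[2,1-c][1,2,4]triazol-2-ium chloride (10 mol%), Et3N (20 mol%), THF (0.05 M), rt, Ar
Reagents that add atoms: none
Why: Et3N deprotonates the triazolium salt to the carbene, which adds to the formyl carbon (C4) of 11; proton transfer gives the enaminol 12, an acyl anion equivalent, so the polarity of the aldehyde carbon is reversed. Its nucleophilic C4 adds to the ketone carbon C3, held in reach through C4a–C8a–O1–C2, in a 6-exo-trig closure that forms the C3–C4 bond and ring C; proton transfer and loss of the carbene leave the tertiary α-hydroxy ketone 13 and return the catalyst. The closest known reaction type is the carbene-catalysed intramolecular crossed aldehyde–ketone benzoin cyclisation of 2-(2-oxoalkoxy)benzaldehydes to 3-hydroxychroman-4-ones. The new C3 stereocentre has no controlling element (achiral catalyst, no other stereocentre), so 13 should be racemic, which does not matter because C3 becomes sp2 in step 8. The selectivity needed is donor/acceptor assignment and benzoin over aldol: only the aldehyde has the C–H needed to form the enaminol and the ketone is the only electrophile left, placed for a six-membered transition state, so role reversal is excluded by the substrate and homo-coupling is disfavoured at this dilution. Enolisation of the O–CH2–CO unit and aldol closure onto the aldehyde are held back by the weak amine base in substoichiometric amount and by fast carbene addition to the aldehyde. The prenyl and allyl alkenes are unactivated and should not act as acceptors for the enaminol.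

Step 8
Reactants: 13 (±)-3-(3,4-dimethoxyphenyl)-3-hydroxy-6-methoxy-8-(3-methylbut-2-enyl)-7-(prop-2-enyloxy)chroman-4-one
Product: 15 3-(3,4-dimethoxyphenyl)-6-methoxy-8-(3-methylbut-2-enyl)-7-(prop-2-enyloxy)chromen-4-one, via chlorosulfite ester 14 (not isolated)
Conditions: SOCl2, pyridine, CH2Cl2, 0 °C to rt
Reagents that add atoms: none
Why: Dehydration of a tertiary alcohol with thionyl chloride and pyridine; the chlorosulfite 14 should lose SO2 and chloride with removal of a C2 proton, and since C2 carries the only β-hydrogens and the product is a vinylogous ester conjugated with ring B, only one alkene can form. The pyridine-buffered medium contains no free strong acid, so the prenyl and allyl groups should survive, and the C3 stereocentre disappears.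

Step 9
Reactants: 15 3-(3,4-dimethoxyphenyl)-6-methoxy-8-(3-methylbut-2-enyl)-7-(prop-2-enyloxy)chromen-4-one
Product: 16 3-(3,4-dimethoxyphenyl)-7-hydroxy-6-methoxy-8-(3-methylbut-2-enyl)chromen-4-one
Conditions: Pd(PPh3)4 (5 mol%), morpholine, THF, rt; aq. NH4Cl work-up
Reagents that add atoms: none
Why: Tsuji–Trost-type deallylation; zerovalent palladium should ionise the allyl aryl ether to a π-allyl complex and the C7 phenoxide (a good leaving group, vinylogous to the C4 carbonyl), and morpholine captures the allyl unit. The prenyl chain has no leaving group and is inert, and no acid is involved, so the phenol/prenyl pair is released intact.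

## Compound list

1 | 4-methoxyresorcinol (4-methoxybenzene-1,3-diol) | COc1ccc(O)cc1O | starting material
2 | N-[(2,4-dihydroxy-5-methoxyphenyl)methylidene]-N-methylmethanaminium dichlorophosphate (aryl iminium salt) | COc1cc(C=[N+](C)C)c(O)cc1O.[O-]P(=O)(Cl)Cl | intermediate (not isolated)
3 | 2,4-dihydroxy-5-methoxybenzaldehyde | COc1cc(C=O)c(O)cc1O | intermediate
4 | 3-chloro-3-methylbut-1-yne | C#CC(C)(C)Cl | starting material
5 | 2-hydroxy-5-methoxy-4-(2-methylbut-3-yn-2-yloxy)benzaldehyde | COc1cc(C=O)c(O)cc1OC(C)(C)C#C | intermediate
6 | 2-hydroxy-5-methoxy-4-(2-methylbut-3-en-2-yloxy)benzaldehyde | COc1cc(C=O)c(O)cc1OC(C)(C)C=C | intermediate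
7 | (±)-2-hydroxy-5-methoxy-3-(3-methylbut-2-enyl)-4-oxocyclohexa-1,5-diene-1-carbaldehyde (cyclohexadienone tautomer) | COC1=CC(C=O)=C(O)C(CC=C(C)C)C1=O | intermediate (not isolated)
8 | 2,4-dihydroxy-5-methoxy-3-(3-methylbut-2-enyl)benzaldehyde | COc1cc(C=O)c(O)c(CC=C(C)C)c1O | intermediate
9 | 2-hydroxy-5-methoxy-3-(3-methylbut-2-enyl)-4-(prop-2-enyloxy)benzaldehyde | COc1cc(C=O)c(O)c(CC=C(C)C)c1OCC=C | intermediate
10 | 2-bromo-1-(3,4-dimethoxyphenyl)ethanone | COc1ccc(C(=O)CBr)cc1OC | starting material
11 | 2-[2-(3,4-dimethoxyphenyl)-2-oxoethoxy]-5-methoxy-3-(3-methylbut-2-enyl)-4-(prop-2-enyloxy)benzaldehyde | C=CCOc1c(OC)cc(C=O)c(OCC(=O)c2ccc(OC)c(OC)c2)c1CC=C(C)C | intermediate (key-step precursor)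
12 | Breslow enaminol of 11: the former formyl carbon carries OH and is doubly bonded to C3 of 2-mesityl-2,5,6,7-tetrahydro-3H-pyrrolo[2,1-c][1,2,4]triazole (alkene geometry not defined) | C=CCOc1c(OC)cc(C(O)=C2N(c3c(C)cc(C)cc3C)N=C3CCCN23)c(OCC(=O)c2ccc(OC)c(OC)c2)c1CC=C(C)C | intermediate (not isolated)
13 | (±)-3-(3,4-dimethoxyphenyl)-3-hydroxy-6-methoxy-8-(3-methylbut-2-enyl)-7-(prop-2-enyloxy)chroman-4-one (racemic at C3) | C=CCOc1c(OC)cc2c(c1CC=C(C)C)OCC(O)(c1ccc(OC)c(OC)c1)C2=O | intermediate (key-step product)
14 | (±)-3-(3,4-dimethoxyphenyl)-6-methoxy-8-(3-methylbut-2-enyl)-4-oxo-7-(prop-2-enyloxy)chroman-3-yl chlorosulfite | C=CCOc1c(OC)cc2c(c1CC=C(C)C)OCC(OS(Cl)=O)(c1ccc(OC)c(OC)c1)C2=O | intermediate (not isolated)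
15 | 3-(3,4-dimethoxyphenyl)-6-methoxy-8-(3-methylbut-2-enyl)-7-(prop-2-enyloxy)chromen-4-one | C=CCOc1c(OC)cc2c(c1CC=C(C)C)occ(-c1ccc(OC)c(OC)c1)c2=O | intermediate
16 | 3-(3,4-dimethoxyphenyl)-7-hydroxy-6-methoxy-8-(3-methylbut-2-enyl)chromen-4-one (no stereocentre) | COc1ccc(-c2coc3c(CC=C(C)C)c(O)c(OC)cc3c2=O)cc1OC | target

## Step count and least certain steps

Total: 9 steps. Longest linear sequence: 9 steps (1 to 16); 4 and 10 enter as purchased compounds.

Step 7 (key step). The most likely failure is enolisation of the O–CH2–CO unit by the base, followed by aldol closure onto the aldehyde and loss of water to a five-membered ring, outrunning carbene addition. The second risk is slow enaminol formation, because the aldehyde is deactivated by its ortho and para alkoxy groups. Fallback: setting out from 9, ring C would be closed at O1–C2 by the polar deoxybenzoin sequence.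
- Addition of 3,4-dimethoxybenzylmagnesium chloride (excess, THF, 0 °C; the first equivalent is consumed by the phenol) should give (±)-1-[2-hydroxy-5-methoxy-3-(3-methylbut-2-enyl)-4-(prop-2-enyloxy)phenyl]-2-(3,4-dimethoxyphenyl)ethanol F1.
- Oxidation of the benzylic carbinol (MnO2, CH2Cl2) should give 1-[2-hydroxy-5-methoxy-3-(3-methylbut-2-enyl)-4-(prop-2-enyloxy)phenyl]-2-(3,4-dimethoxyphenyl)ethanone F2.
- One-carbon insertion with N,N-dimethylformamide dimethyl acetal (toluene, 90 °C, then dilute AcOH) should close the pyranone and come back to the route at 15.

Step 6. Premature aldol cyclodehydration of the product under carbonate, or incomplete alkylation of the chelated and doubly flanked phenol, would erode the supply of 11. Fallback: setting out from 9 and 10, the same O1–C2 bond is formed with no base present.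
- 10 is converted with HCO2Na in aqueous EtOH (reflux) through 2-(3,4-dimethoxyphenyl)-2-oxoethyl formate F3, solvolysed in the same pot, into 2-hydroxy-1-(3,4-dimethoxyphenyl)ethanone F4.
- A Mitsunobu etherification of 9 with F4 (PPh3, diisopropyl azodicarboxylate, THF, 0 °C to rt) should come back to the route at 11.

Step 8. Capture of the C3 centre by chloride in place of elimination, or ionisation at C3 followed by an α-ketol-type shift, could divert the chlorosulfite; traces of unbuffered acid could also add to the prenyl alkene. Fallback: setting out from 13, the hydroxyl is removed reductively and the alkene is introduced by oxidation.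
- SmI2 (THF–MeOH, −78 °C) should cleave the C3–O bond of the α-hydroxy ketone to (±)-3-(3,4-dimethoxyphenyl)-6-methoxy-8-(3-methylbut-2-enyl)-7-(prop-2-enyloxy)chroman-4-one F5.
- Enolisation with silylation (LiHMDS, Me3SiCl, THF, −78 °C) should give 3-(3,4-dimethoxyphenyl)-6-methoxy-8-(3-methylbut-2-enyl)-7-(prop-2-enyloxy)-4-(trimethylsilyloxy)-2H-chromene F6.
- Saegusa–Ito oxidation (Pd(OAc)2, MeCN, rt) should create C2=C3 and come back to the route at 15.

Step 4. On prolonged heating a phenolic hydroxyl may add to the new prenyl alkene, or the chain may isomerise by an abnormal Claisen process, since the chain sits between two hydroxyls at high temperature. Fallback: setting out from 3, the hot step is run on a simple allyl group and the prenyl alkene is made afterwards at low temperature.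
- O4-allylation (allyl bromide, K2CO3, acetone) should give 2-hydroxy-5-methoxy-4-(prop-2-enyloxy)benzaldehyde F7.
- Claisen rearrangement (PhNEt2, about 190 °C) should give 2,4-dihydroxy-5-methoxy-3-(prop-2-enyl)benzaldehyde F8.
- Olefin cross-metathesis with 2-methylbut-2-ene (second-generation Grubbs catalyst, CH2Cl2, 40 °C) should convert the allyl into the prenyl group and come back to the route at 8.

## Further compounds

F1 | step 7 | (±)-1-[2-hydroxy-5-methoxy-3-(3-methylbut-2-enyl)-4-(prop-2-enyloxy)phenyl]-2-(3,4-dimethoxyphenyl)ethanol | C=CCOc1c(OC)cc(C(O)Cc2ccc(OC)c(OC)c2)c(O)c1CC=C(C)C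
F2 | step 7 | 1-[2-hydroxy-5-methoxy-3-(3-methylbut-2-enyl)-4-(prop-2-enyloxy)phenyl]-2-(3,4-dimethoxyphenyl)ethanone | C=CCOc1c(OC)cc(C(=O)Cc2ccc(OC)c(OC)c2)c(O)c1CC=C(C)C
F3 | step 6 | 2-(3,4-dimethoxyphenyl)-2-oxoethyl formate | COc1ccc(C(=O)COC=O)cc1OC
F4 | step 6 | 2-hydroxy-1-(3,4-dimethoxyphenyl)ethanone | COc1ccc(C(=O)CO)cc1OC
F5 | step 8 | (±)-3-(3,4-dimethoxyphenyl)-6-methoxy-8-(3-methylbut-2-enyl)-7-(prop-2-enyloxy)chroman-4-one | C=CCOc1c(OC)cc2c(c1CC=C(C)C)OCC(c1ccc(OC)c(OC)c1)C2=O
F6 | step 8 | 3-(3,4-dimethoxyphenyl)-6-methoxy-8-(3-methylbut-2-enyl)-7-(prop-2-enyloxy)-4-(trimethylsilyloxy)-2H-chromene | C=CCOc1c(OC)cc2c(c1CC=C(C)C)OCC(c1ccc(OC)c(OC)c1)=C2O[Si](C)(C)C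
F7 | step 4 | 2-hydroxy-5-methoxy-4-(prop-2-enyloxy)benzaldehyde | COc1cc(C=O)c(O)cc1OCC=C
F8 | step 4 | 2,4-dihydroxy-5-methoxy-3-(prop-2-enyl)benzaldehyde | COc1cc(C=O)c(O)c(CC=C)c1O
A1 | alternative 1 | 4-methoxy-3-(methoxymethoxy)-2-(trimethylsilyl)phenyl trifluoromethanesulfonate | COCOc1c(OC)ccc(OS(=O)(=O)C(F)(F)F)c1[Si](C)(C)C
A2 | alternative 1 | potassium 2-methylbut-3-en-2-olate | [K+].[O-]C(C)(C)C=C
A3 | alternative 1 | 4-methoxy-3-(methoxymethoxy)-2-(3-methylbut-2-enyl)phenol | COCOc1c(OC)ccc(O)c1CC=C(C)C
A4 | alternative 2 | (Z)-3-[4-methoxy-3-(prop-2-enyloxy)phenoxy]-2-(3,4-dimethoxyphenyl)prop-2-enoic acid | OC(=O)/C(c1ccc(OC)c(OC)c1)=C\Oc1ccc(OC)c(OCC=C)c1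
A5 | alternative 2 | 7-allyloxy-3-(3,4-dimethoxyphenyl)-6-methoxychromen-4-one | C=CCOc1cc2occ(-c3ccc(OC)c(OC)c3)c(=O)c2cc1OC
A6 | alternative 3 | (±)-4-{(E)-2-[2-(3,4-dimethoxybenzyl)-1,3-dioxolan-2-yl]ethenyl}-4-methoxy-2-(3-methylbut-2-enyl)-3-(propan-2-yloxy)cyclobut-2-en-1-one | O=C1C(CC=C(C)C)=C(OC(C)C)C1(OC)/C=C/C1(Cc2ccc(OC)c(OC)c2)OCCO1
A7 | alternative 3 | 2-[2-(3,4-dimethoxybenzyl)-1,3-dioxolan-2-yl]-4-methoxy-6-(3-methylbut-2-enyl)-5-(propan-2-yloxy)phenol | CC(C)Oc1c(OC)cc(C2(Cc3ccc(OC)c(OC)c3)OCCO2)c(O)c1CC=C(C)C
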